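## Analysis of the target

The target is a sesquineolignan made of four guaiacyl-type rings. Ring A is the aryl ketone, ring B the central 1,2,3,5-tetrasubstituted phenol, ring C the arene of a 7-methoxy-2,3-dihydrobenzofuran (O1, C2, C3), and ring D the guaiacyl group on C2. Rings B and C are joined by a 2,6-diaryl-3,7-dioxabicyclo[3.3.0]octane (furofuran), numbered here C7/C8/C9 on the ring B side and C7'/C8'/C9' on the ring C side, with ether links C7–O–C9' and C7'–O–C9.

There are seven stereocentres in three units that do not communicate. The furofuran is 7S,7'S,8R,8'R (cis-fused, both aryl groups exo). The dihydrobenzofuran is 2S,3S, which means ring D and the hydroxymethyl group are cis, the less stable arrangement. Cα of the 3-hydroxy-1-aryl-2-arylpropan-1-one that links ring A to C5 of ring B is S.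

Cα is benzylic, α to a ketone and β to a hydroxyl, so base epimerizes it, dehydrates it to the enone or cleaves it by retro-aldol. The cis C2–O1 bond and the furofuran benzylic ethers are acid-labile, and three phenols are free. The difficulty is one of order: a furofuran that is best closed with acid must coexist with an acid-sensitive cis-phenylcoumaran and, later, a base-sensitive ketone.

The strategy rests on one feature. C7 is para to the phenolic oxygen of ring B and C7' is para to O1 on ring C. Both furofuran C–O bonds at these carbons can therefore form and break reversibly through stabilized benzylic cations, so C7 and C7' can be left to equilibrium once C8 and C8' are fixed.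

## Retrosynthetic reasoning

**Cα–aryl bond (38 ⇒ 37 ⇒ 26 + 34).** The most fragile stereocentre is made last. After global desilylation of 37, the bond between Cα and C5 of ring B is cut, giving the aryl iodide 26 and the racemic α-bromoketone 34. Cutting here lets the ketone side chain enter by a low-temperature, non-basic, stereoconvergent nickel-catalysed arylation in which the catalyst, not the distant substrate stereocentres, sets Cα. The iodine ortho to the ring B oxygen is carried from the start as a silent handle.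

**C7–O and C7'–O bonds (26 ⇒ 25 ⇒ 24).** Both tetrahydrofuran rings are opened at their benzylic C–O bonds, leading to the open-chain tetraol 24. These bonds are chosen because they are the ones that form reversibly. The forward reaction therefore needs no control over the two carbinol configurations of 24 and only has to keep ionization away from C2 of the dihydrobenzofuran.

**C7–C8 and C7'–C8' bonds (24 ⇒ 23 ⇒ 22 ⇒ 18 + 19 + 15).** Tetraol 24 is the full reduction product of keto lactone 23, which comes from dithioacetal 22. The four-carbon core C9–C8–C8'–C9' is the butenolide 19, whose menthyloxy group fixes C8 and C8' in absolute terms. Ring B enters as the acyl anion equivalent 18 by conjugate addition, and the ring C/D unit enters as aldehyde 15 by aldol trapping. The cheap ring B piece is used as the anion, so the valuable aldehyde 15 needs no extra steps and the ring B pivalate falls off in the reduction to uncover the phenol.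

**C2–C3 bond of the dihydrobenzofuran (15 ⇒ 13 ⇒ 12 ⇒ 11 ⇒ 10).** The aldehyde comes from bromide 13 by halogen–metal exchange and formylation, and the silyloxymethyl group from ester 11. The cis ring is cut between C2 and C3: a donor/acceptor carbene at C3 inserts into the benzylic ether C–H that becomes C2. This sets both centres in one catalyst-controlled event and gives the cis isomer kinetically, which no equilibrating method would.

**Diazo ester and ether (10 ⇒ 9 ⇒ 8 ⇒ 6 ⇒ 5 ⇒ 4 + 3; 3 ⇒ 2 ⇒ 1).** The arylacetate 9 is the one-carbon homologue of aldehyde 5 by reduction, chlorination and carbonylation. Ether 5 is cut at the benzylic C–O bond into phenol 4 and alcohol 3, which comes from 1.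

**Small fragments (18 ⇒ 17 ⇒ 16; 34 ⇒ 32 ⇒ 31 ⇒ 28 + 29; 28 ⇒ 27).** The dithioacetal is two steps from 16. The bromoketone is cut at the aryl–carbonyl carbon bond into the aryl bromide 28 and aldehyde 29, then oxidized and brominated.

## Alternatives that were turned down

**Alternative 1:** This route cuts the C3–C3a bond of the dihydrobenzofuran and reaches the cis ester A1, which is identical with 11, by ring contraction of the 3-diazoflavanone A2. Irradiation of A2 in methanol would trigger a Wolff rearrangement in which the ring C carbon migrates to the carbene carbon, and the ketene is trapped as the methyl ester.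
- For it: A2 derives from a chalcone made by a simple aldol, C2 can be set by an asymmetric oxa-Michael cyclization, and no carbonylative homologation is needed. On step count to A1 it is at least as short as steps 3–8.
- Against it: C3 is created by protonation of an ester enol after the rearrangement, so the cis geometry depends on substrate-controlled kinetic protonation of the less stable epimer. Flavanones also racemize by ring opening to the chalcone under the basic diazo-transfer conditions needed to make A2.
- Comparison: it addresses only the phenylcoumaran and leaves the furofuran and Cα unsolved. The chosen route sets C2 and C3 together under catalyst control and puts its main risk into a reversible, self-correcting step.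

**Alternative 2:** This route cuts C7–C8 and C8'–C9' and assembles the furofuranone A3 by a (3+2) cycloaddition. Fluoride (CsF) would release a carbonyl ylide from the α-chloro (trimethylsilyl)methyl ether A4, which adds across the double bond of the γ-aryl butenolide A5 anti to its aryl group.
- For it: it is more convergent than the chosen route. Two C–C bonds and the cis ring fusion arise in one step, without mercury or hydride steps.
- Against it: A4 is the chloro ether of an electron-rich benzaldehyde and ionizes very easily. The γ-hydrogen of A5 is benzylic and vinylogously acidic, so A5 can racemize through its hydroxyfuran tautomer under basic fluoride. The C7 configuration is fixed kinetically by the exo/endo preference with no means of correction at the lactone stage. The C9 carbonyl of A3 must still be removed by reduction to the lactol and Lewis-acid-mediated deoxygenation, and the methoxymethyl group needs acid.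
- Comparison: the chosen route gives up one-step convergence but gains C8/C8' from a configurationally stable auxiliary-bearing butenolide, C7/C7' by equilibrium, and the right oxidation level at C9.

**Alternative 3:** This route cuts C8–C8' and the C9–O–C7' bond and folds the epoxy cinnamyl ether A7 into the silylated furofuran A6. Cp2TiCl (trivalent titanium) would open the epoxide to a C8 radical, which cyclizes 5-exo onto the cinnamyl alkene. Iodine then lets the C9 alkoxide close onto C7'.
- For it: one flask makes a C–C bond, two rings and three stereocentres. It avoids the dithioacetal, mercury and hydride steps and is clearly the shortest path to the bicycle, which is a real advantage over the chosen route.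
- Against it: all absolute stereochemistry hangs on the C7 carbinol of A7, an acid-labile electron-rich benzylic ether next to an epoxide. The C8–C8' relationship is set by a radical cyclization in which the trans isomer cannot close the second ring and is lost. C7' is fixed kinetically in a benzylic substitution.
- Comparison: the chosen route is longer but every furofuran centre is either auxiliary-defined or thermodynamically corrected, so no material is lost to diastereomers.

Key step: step 17

Assumption: butenolide 19, aldehyde 29 and both antipodes of Rh2(PTTL)4 are taken as purchasable; 19 is otherwise one step from 5-hydroxyfuran-2(5H)-one and l-menthol.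

Assumption: the sense of induction of Rh2(R-PTTL)4 in step 8 and of the pybox ligand in step 23 is assigned by analogy with simpler substrates; the mirror-image catalyst or ligand is used if the opposite sense is found.

## Route

Step 1
Reactants: 1 vanillin
Product: 2 3-methoxy-4-[(triisopropylsilyl)oxy]benzaldehyde
Conditions: TIPSCl, imidazole, DMF, rt
Reagents that add atoms: chlorotriisopropylsilane CC(C)[Si](Cl)(C(C)C)C(C)C
Why: Standard phenol silylation; the bulky aryl TIPS ether survives the base, hydride, organolithium and mild acid used later and is a weaker cation donor than a free or alkylated phenol.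

Step 2
Reactants: 2 3-methoxy-4-[(triisopropylsilyl)oxy]benzaldehyde
Product: 3 {3-methoxy-4-[(triisopropylsilyl)oxy]phenyl}methanol
Conditions: NaBH4, MeOH/THF, 0 °C
Reagents that add atoms: none
Why: Borohydride reduction of an aryl aldehyde; the aryl silyl ether is untouched at 0 °C.

Step 3
Reactants: 4 5-bromo-2-hydroxy-3-methoxybenzaldehyde; 3 {3-methoxy-4-[(triisopropylsilyl)oxy]phenyl}methanol
Product: 5 5-bromo-3-methoxy-2-({3-methoxy-4-[(triisopropylsilyl)oxy]phenyl}methoxy)benzaldehyde
Conditions: PPh3, DIAD, THF, 0 °C → rt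
Reagents that add atoms: none
Why: Mitsunobu etherification of an acidic salicylaldehyde phenol with a primary benzylic alcohol; it avoids the unstable p-silyloxybenzyl halide and basic conditions that could strip the aryl silyl ether.

Step 4
Reactants: 5 5-bromo-3-methoxy-2-({3-methoxy-4-[(triisopropylsilyl)oxy]phenyl}methoxy)benzaldehyde
Product: 6 [5-bromo-3-methoxy-2-({3-methoxy-4-[(triisopropylsilyl)oxy]phenyl}methoxy)phenyl]methanol
Conditions: NaBH4, MeOH/THF, 0 °C
Reagents that add atoms: none
Why: Chemoselective aldehyde reduction; aryl bromide and both ethers are inert.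

Step 5
Reactants: 6 [5-bromo-3-methoxy-2-({3-methoxy-4-[(triisopropylsilyl)oxy]phenyl}methoxy)phenyl]methanol
Product: 8 benzylic chloride {4-[(4-bromo-2-(chloromethyl)-6-methoxyphenoxy)methyl]-2-methoxyphenoxy}triisopropylsilane, via benzylic mesylate 7 (not isolated)
Conditions: MsCl, Et3N, CH2Cl2, 0 °C; LiCl, DMF, rt
Reagents that add atoms: lithium chloride [Li+].[Cl-]
Why: Sulfonylation and SN2 displacement by chloride under buffered conditions; no free acid is produced that could cleave the p-silyloxybenzyl ether.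

Step 6
Reactants: 8 benzylic chloride {4-[(4-bromo-2-(chloromethyl)-6-methoxyphenoxy)methyl]-2-methoxyphenoxy}triisopropylsilane
Product: 9 methyl 2-[5-bromo-3-methoxy-2-({3-methoxy-4-[(triisopropylsilyl)oxy]phenyl}methoxy)phenyl]acetate
Conditions: PdCl2(PPh3)2 (3 mol%), CO (1 atm), MeOH (10 equiv), K2CO3, THF, 45 °C
Reagents that add atoms: carbon monoxide [C-]#[O+]; methanol CO
Why: Palladium-catalysed methoxycarbonylation of a benzylic chloride; oxidative addition to the benzylic C–Cl bond is much faster than to the electron-rich aryl bromide with a triphenylphosphine catalyst at this temperature, and THF with limited methanol suppresses solvolysis.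

Step 7
Reactants: 9 methyl 2-[5-bromo-3-methoxy-2-({3-methoxy-4-[(triisopropylsilyl)oxy]phenyl}methoxy)phenyl]acetate
Product: 10 methyl 2-diazo-2-[5-bromo-3-methoxy-2-({3-methoxy-4-[(triisopropylsilyl)oxy]phenyl}methoxy)phenyl]acetate
Conditions: 4-acetamidobenzenesulfonyl azide, DBU, MeCN, 0 °C → rt
Reagents that add atoms: 4-acetamidobenzenesulfonyl azide CC(=O)Nc1ccc(cc1)S(=O)(=O)N=[N+]=[N-]
Why: Regitz diazo transfer to an arylacetate, the standard entry to donor/acceptor diazo esters.

Step 8
Reactants: 10 methyl 2-diazo-2-[5-bromo-3-methoxy-2-({3-methoxy-4-[(triisopropylsilyl)oxy]phenyl}methoxy)phenyl]acetate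
Product: 11 methyl (2S,3R)-5-bromo-7-methoxy-2-{3-methoxy-4-[(triisopropylsilyl)oxy]phenyl}-2,3-dihydro-1-benzofuran-3-carboxylate (cis)
Conditions: Rh2(R-PTTL)4 (dirhodium tetrakis[N-phthaloyl-(R)-tert-leucinate], 1 mol%), toluene, −60 °C
Reagents that add atoms: none
Why: Intramolecular 1,5 C–H insertion of the rhodium carbene into the benzylic ether C–H, a known route to cis-2-aryl-2,3-dihydrobenzofuran-3-carboxylates including 5-bromo examples; the concerted insertion sets C2 and C3 together, the cis isomer is the kinetic product, and the chiral carboxylate ligands select the enantiotopic C–H bond.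

Step 9
Reactants: 11 methyl (2S,3R)-5-bromo-7-methoxy-2-{3-methoxy-4-[(triisopropylsilyl)oxy]phenyl}-2,3-dihydro-1-benzofuran-3-carboxylate
Product: 12 [(2S,3S)-5-bromo-7-methoxy-2-{3-methoxy-4-[(triisopropylsilyl)oxy]phenyl}-2,3-dihydro-1-benzofuran-3-yl]methanol
Conditions: i-Bu2AlH, CH2Cl2, −78 → 0 °C; aq. potassium sodium tartrate
Reagents that add atoms: none
Why: Ester reduction with a Lewis acidic, non-basic hydride removes the epimerizable α-aryl ester before any base is used; the descriptor at C3 changes from R to S only because the substituent priorities change.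

Step 10
Reactants: 12 [(2S,3S)-5-bromo-7-methoxy-2-{3-methoxy-4-[(triisopropylsilyl)oxy]phenyl}-2,3-dihydro-1-benzofuran-3-yl]methanol
Product: 13 (2S,3S)-5-bromo-7-methoxy-2-{3-methoxy-4-[(triisopropylsilyl)oxy]phenyl}-3-{[(triisopropylsilyl)oxy]methyl}-2,3-dihydro-1-benzofuran
Conditions: TIPSCl, imidazole, DMF, rt
Reagents that add atoms: chlorotriisopropylsilane CC(C)[Si](Cl)(C(C)C)C(C)C
Why: Silylation of a primary alcohol; a primary TIPS ether withstands the later organometallic, mercury and sulfonic acid steps yet is cleaved by fluoride at the end.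

Step 11
Reactants: 13 (2S,3S)-5-bromo-7-methoxy-2-{3-methoxy-4-[(triisopropylsilyl)oxy]phenyl}-3-{[(triisopropylsilyl)oxy]methyl}-2,3-dihydro-1-benzofuran
Product: 15 (2S,3S)-7-methoxy-2-{3-methoxy-4-[(triisopropylsilyl)oxy]phenyl}-3-{[(triisopropylsilyl)oxy]methyl}-2,3-dihydro-1-benzofuran-5-carbaldehyde, via aryllithium 14 (not isolated)
Conditions: n-BuLi, THF, −78 °C; DMF, −78 → 0 °C
Reagents that add atoms: N,N-dimethylformamide CN(C)C=O
Why: Bromine–lithium exchange is faster than any deprotonation at −78 °C and the aryllithium is formylated by DMF (Bouveault formylation); the new aldehyde lies para to O1, as the later cation chemistry requires.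

Step 12
Reactants: 16 5-iodovanillin
Product: 17 4-formyl-2-iodo-6-methoxyphenyl 2,2-dimethylpropanoate
Conditions: pivaloyl chloride, Et3N, DMAP (cat.), CH2Cl2, rt
Reagents that add atoms: pivaloyl chloride CC(C)(C)C(Cl)=O
Why: Acylation of an acidic phenol; the hindered pivalate flanked by iodine and methoxy resists enolates and amide bases at −78 °C and is removed later by LiAlH4 without a separate step.

Step 13
Reactants: 17 4-formyl-2-iodo-6-methoxyphenyl 2,2-dimethylpropanoate
Product: 18 4-[bis(phenylsulfanyl)methyl]-2-iodo-6-methoxyphenyl 2,2-dimethylpropanoate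
Conditions: PhSH (2.2 equiv), BF3·OEt2 (0.3 equiv), CH2Cl2, 0 °C
Reagents that add atoms: benzenethiol Sc1ccccc1
Why: Lewis-acid-catalysed dithioacetalization of an aryl aldehyde; the diphenyl dithioacetal is acidic enough for a lithium amide, so no alkyllithium meets the aryl iodide.

Step 14
Reactants: 18 4-[bis(phenylsulfanyl)methyl]-2-iodo-6-methoxyphenyl 2,2-dimethylpropanoate; 19 (5R)-5-{[(1R,2S,5R)-5-methyl-2-(propan-2-yl)cyclohexyl]oxy}furan-2(5H)-one; 15 (2S,3S)-7-methoxy-2-{3-methoxy-4-[(triisopropylsilyl)oxy]phenyl}-3-{[(triisopropylsilyl)oxy]methyl}-2,3-dihydro-1-benzofuran-5-carbaldehyde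
Product: 22 (3S,4R,5R)-all-trans lactone carrying at C3 the hydroxy(dihydrobenzofuran-5-yl)methyl group from 15 (carbinol epimers) at C4 the ring B bis(phenylsulfanyl)methyl group and at C5 the menthyloxy group, via lithiated dithioacetal 20 (not isolated), via lithium enolate 21 (not isolated)
Conditions: LiN(i-Pr)2, THF, −78 °C; 19, −78 °C; 15, −78 °C; AcOH quench at −78 °C
Reagents that add atoms: none
Why: Tandem conjugate addition–aldol on a chiral 5-alkoxybutenolide, a known route to lignan precursors; the sulfur-stabilized carbanion adds to C4 anti to the menthyloxy group and the enolate takes up the aldehyde anti to the new C4 substituent, so C4 and C3 become C8 and C8' with the R,R configuration, while the carbinol configuration is left open because it does not matter later.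

Step 15
Reactants: 22 (3S,4R,5R)-all-trans dithioacetal lactone
Product: 23 (3S,4R,5R)-all-trans keto lactone with the 4-(pivaloyloxy)-3-iodo-5-methoxybenzoyl group at C4
Conditions: Hg(ClO4)2·3H2O, CaCO3, THF/H2O, 0 °C
Reagents that add atoms: water O
Why: Thiophilic mercury-promoted hydrolysis of the diaryl dithioacetal under carbonate buffering, which protects the menthyl acetal and silyl ethers; the C4 hydrogen becomes enolizable but already sits in the thermodynamically preferred all-trans arrangement.

Step 16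
Reactants: 23 (3S,4R,5R)-all-trans keto lactone
Product: 24 (2R,3R)-1-(4-hydroxy-3-iodo-5-methoxyphenyl)-2,3-bis(hydroxymethyl)-4-[(2S,3S)-7-methoxy-2-{3-methoxy-4-[(triisopropylsilyl)oxy]phenyl}-3-{[(triisopropylsilyl)oxy]methyl}-2,3-dihydro-1-benzofuran-5-yl]butane-1,4-diol (epimers at C1 and C4)
Conditions: LiAlH4, THF, 0 °C → rt; aq. potassium sodium tartrate
Reagents that add atoms: none
Why: One hydride reduction takes the ketone to the C7 carbinol, opens the lactone and its menthyl acetal to the C9' and C9 primary alcohols and cleaves the aryl pivalate to the free ring B phenol; the intermediate aldehydes are reduced faster than they enolize, so C8 and C8' are preserved, and the aryl iodide and TIPS ethers tolerate LiAlH4 at this temperature.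

Step 17
Reactants: 24 (2R,3R)-tetraol
Product: 25 (7S,7'S,8R,8'R)-furofuran: 2-iodo-6-methoxy-4-{6-exo-[(2S,3S)-7-methoxy-2-{3-methoxy-4-[(triisopropylsilyl)oxy]phenyl}-3-{[(triisopropylsilyl)oxy]methyl}-2,3-dihydro-1-benzofuran-5-yl]-3,7-dioxabicyclo[3.3.0]oct-2-exo-yl}phenol
Conditions: (1S)-(+)-10-camphorsulfonic acid (0.2 equiv), 4 Å molecular sieves, CH2Cl2 (0.01 M), 0 °C → rt
Reagents that add atoms: none
Why: Protonation and loss of water at the C7 carbinol gives a cation that the free para phenol of ring B turns into a protonated p-quinone methide, and the C7' carbinol ionizes in the same way with help from the para oxygen O1 of ring C; the closest known reaction is the acid-mediated cyclodehydration of 1,4-diaryl-2,3-bis(hydroxymethyl)butane-1,4-diols to 2,6-diaryl-3,7-dioxabicyclo[3.3.0]octanes. The C9' hydroxyl adds to C7 and the C9 hydroxyl to C7', each a 5-exo-trig closure onto the exocyclic cationic carbon, so both tetrahydrofuran rings and the C7–O and C7'–O bonds form in one flask. The 8R,8'R arrangement fixed in step 14 is the one that lets the two rings fuse cis, and the new centres C7 and C7' are set by these bridgeheads under thermodynamic control: each closure is reversible, an aryl group on the concave face is strained and re-ionizes, and the mixture drains into the diexo 7S,7'S isomer whatever the carbinol configurations of 24. The step needs ionization at the two carbinols and not at C2 of the cis-dihydrobenzofuran, and O- rather than C-alkylation. The first is secured because the carbinol and tetrahydrofuran oxygens are far more basic than the aryl ether oxygen O1, because ring B has a free phenol and ring C the O1 donor while ring D is held as the weaker silyloxy donor, and because only a catalytic sulfonic acid at or below room temperature is used. The second is secured by the faster, reversible 5-exo oxygen attack and by stopping once the epi isomers have converged, before Friedel–Crafts closure onto a neighbouring ring can compete. The sieves take up the two equivalents of water and protect both TIPS ethers.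

Step 18
Reactants: 25 (7S,7'S,8R,8'R)-furofuran phenol
Product: 26 ring B tert-butyldimethylsilyl ether of 25
Conditions: TBSOTf, 2,6-lutidine, CH2Cl2, −40 → 0 °C
Reagents that add atoms: tert-butyldimethylsilyl trifluoromethanesulfonate CC(C)(C)[Si](C)(C)OS(=O)(=O)C(F)(F)F
Why: The hindered 2-iodo-6-methoxyphenol needs the silyl triflate; excess lutidine keeps the medium basic so the furofuran ethers are not ionized, and the TBS group is small enough to leave the neighbouring carbon accessible in step 23.

Step 19
Reactants: 27 4-bromo-2-methoxyphenol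
Product: 28 (4-bromo-2-methoxyphenoxy)(tert-butyl)dimethylsilane
Conditions: TBSCl, imidazole, DMF, rt
Reagents that add atoms: tert-butylchlorodimethylsilane CC(C)(C)[Si](C)(C)Cl
Why: Routine phenol silylation; the aryl TBS ether is the most easily removed of the final silyl groups.

Step 20
Reactants: 28 (4-bromo-2-methoxyphenoxy)(tert-butyl)dimethylsilane; 29 3-[(tert-butyldimethylsilyl)oxy]propanal
Product: 31 rac-3-[(tert-butyldimethylsilyl)oxy]-1-{4-[(tert-butyldimethylsilyl)oxy]-3-methoxyphenyl}propan-1-ol, via aryllithium 30 (not isolated)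
Conditions: n-BuLi, THF, −78 °C; 29, −78 °C
Reagents that add atoms: none
Why: Bromine–lithium exchange and 1,2-addition to an aliphatic aldehyde; the lithium is para to the silyloxy group, so no silyl migration to carbon can occur.

Step 21
Reactants: 31 rac-3-[(tert-butyldimethylsilyl)oxy]-1-{4-[(tert-butyldimethylsilyl)oxy]-3-methoxyphenyl}propan-1-ol
Product: 32 3-[(tert-butyldimethylsilyl)oxy]-1-{4-[(tert-butyldimethylsilyl)oxy]-3-methoxyphenyl}propan-1-one
Conditions: Dess–Martin periodinane, NaHCO3, CH2Cl2, rt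
Reagents that add atoms: none
Why: Neutral buffered oxidation of a benzylic alcohol; the β-silyloxy ketone is not exposed to base and does not eliminate.

Step 22
Reactants: 32 3-[(tert-butyldimethylsilyl)oxy]-1-{4-[(tert-butyldimethylsilyl)oxy]-3-methoxyphenyl}propan-1-one
Product: 34 rac-2-bromo-3-[(tert-butyldimethylsilyl)oxy]-1-{4-[(tert-butyldimethylsilyl)oxy]-3-methoxyphenyl}propan-1-one, via trimethylsilyl enol ether 33 (not isolated)
Conditions: LiN(SiMe3)2, TMSCl, THF, −78 °C; NBS, −78 → 0 °C
Reagents that add atoms: N-bromosuccinimide O=C1CCC(=O)N1Br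
Why: Enolate trapping as the silyl enol ether and electrophilic bromination confines bromine to the α-carbon and spares the electron-rich ring; the low temperature and internal silyl quench prevent loss of the β-silyloxy group.

Step 23
Reactants: 26 ring B silyl ether aryl iodide; 34 rac-2-bromo-3-[(tert-butyldimethylsilyl)oxy]-1-{4-[(tert-butyldimethylsilyl)oxy]-3-methoxyphenyl}propan-1-one
Product: 37 pentasilyl ether of the target with S configuration at Cα, via arylmagnesium chloride 35 (not isolated), via arylzinc iodide 36 (not isolated)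
Conditions: i-PrMgCl·LiCl, THF, −15 → 0 °C; ZnI2, THF; volatiles removed; 34 (1.5 equiv), NiCl2·glyme (10 mol%), chiral 4-aryl pybox ligand (13 mol%), glyme/THF, −30 °C
Reagents that add atoms: none
Why: Iodine–magnesium exchange followed by transmetalation gives an arylzinc without an ortho-lithio silyl ether that could undergo silyl migration, and the stereoconvergent Negishi arylation of racemic α-bromoketones joins it to 34: nickel turns both enantiomers of the bromide into the same α-keto radical, and the chiral pybox–nickel aryl complex sets Cα on bond formation. The reaction is non-basic and runs at −30 °C, so the tertiary α-aryl centre is not racemized, and the remote stereocentres leave the choice to the ligand; 2-iodopropane from the exchange is pumped off so it cannot compete as an electrophile.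

Step 24
Reactants: 37 pentasilyl ether of the target
Product: 38 target: (2S)-3-hydroxy-1-(4-hydroxy-3-methoxyphenyl)-2-{2-hydroxy-3-methoxy-5-[(7S,7'S,8R,8'R)-furofuranyl bearing the (2S,3S)-3-(hydroxymethyl)-2-(4-hydroxy-3-methoxyphenyl)-7-methoxy-2,3-dihydro-1-benzofuran-5-yl group]phenyl}propan-1-one
Conditions: Bu4NF, AcOH (1:1), THF, 0 °C → rt
Reagents that add atoms: none
Why: Fluoride cleaves the three aryl and two primary alkyl silyl ethers; acetic acid buffering keeps phenoxide and alkoxide concentrations low so that Cα does not epimerize, dehydrate or undergo retro-aldol, and no acid strong enough to open the furofuran or the cis-dihydrobenzofuran is present.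

## Compound list

1 | vanillin (4-hydroxy-3-methoxybenzaldehyde) | COc1cc(C=O)ccc1O | starting material
2 | 3-methoxy-4-[(triisopropylsilyl)oxy]benzaldehyde | COc1cc(C=O)ccc1O[Si](C(C)C)(C(C)C)C(C)C | intermediate
3 | {3-methoxy-4-[(triisopropylsilyl)oxy]phenyl}methanol | COc1cc(CO)ccc1O[Si](C(C)C)(C(C)C)C(C)C | intermediate
4 | 5-bromo-2-hydroxy-3-methoxybenzaldehyde | COc1cc(Br)cc(C=O)c1O | starting material
5 | 5-bromo-3-methoxy-2-({3-methoxy-4-[(triisopropylsilyl)oxy]phenyl}methoxy)benzaldehyde | COc1cc(Br)cc(C=O)c1OCc1ccc(O[Si](C(C)C)(C(C)C)C(C)C)c(OC)c1 | intermediate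
6 | [5-bromo-3-methoxy-2-({3-methoxy-4-[(triisopropylsilyl)oxy]phenyl}methoxy)phenyl]methanol | COc1cc(Br)cc(CO)c1OCc1ccc(O[Si](C(C)C)(C(C)C)C(C)C)c(OC)c1 | intermediate
7 | methanesulfonate of 6 | COc1cc(Br)cc(COS(C)(=O)=O)c1OCc1ccc(O[Si](C(C)C)(C(C)C)C(C)C)c(OC)c1 | intermediate (not isolated)
8 | {4-[(4-bromo-2-(chloromethyl)-6-methoxyphenoxy)methyl]-2-methoxyphenoxy}triisopropylsilane | COc1cc(Br)cc(CCl)c1OCc1ccc(O[Si](C(C)C)(C(C)C)C(C)C)c(OC)c1 | intermediate
9 | methyl 2-[5-bromo-3-methoxy-2-({3-methoxy-4-[(triisopropylsilyl)oxy]phenyl}methoxy)phenyl]acetate | COC(=O)Cc1cc(Br)cc(OC)c1OCc1ccc(O[Si](C(C)C)(C(C)C)C(C)C)c(OC)c1 | intermediate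
10 | methyl 2-diazo-2-[5-bromo-3-methoxy-2-({3-methoxy-4-[(triisopropylsilyl)oxy]phenyl}methoxy)phenyl]acetate | COC(=O)C(=[N+]=[N-])c1cc(Br)cc(OC)c1OCc1ccc(O[Si](C(C)C)(C(C)C)C(C)C)c(OC)c1 | intermediate
11 | methyl (2S,3R)-5-bromo-7-methoxy-2-{3-methoxy-4-[(triisopropylsilyl)oxy]phenyl}-2,3-dihydro-1-benzofuran-3-carboxylate (cis) | Brc1cc(OC)c2c(c1)[C@@H](C(=O)OC)[C@@H](c1ccc(O[Si](C(C)C)(C(C)C)C(C)C)c(OC)c1)O2 | intermediate
12 | [(2S,3S)-5-bromo-7-methoxy-2-{3-methoxy-4-[(triisopropylsilyl)oxy]phenyl}-2,3-dihydro-1-benzofuran-3-yl]methanol | Brc1cc(OC)c2c(c1)[C@@H](CO)[C@@H](c1ccc(O[Si](C(C)C)(C(C)C)C(C)C)c(OC)c1)O2 | intermediate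
13 | (2S,3S)-5-bromo-7-methoxy-2-{3-methoxy-4-[(triisopropylsilyl)oxy]phenyl}-3-{[(triisopropylsilyl)oxy]methyl}-2,3-dihydro-1-benzofuran | Brc1cc(OC)c2c(c1)[C@@H](CO[Si](C(C)C)(C(C)C)C(C)C)[C@@H](c1ccc(O[Si](C(C)C)(C(C)C)C(C)C)c(OC)c1)O2 | intermediate
14 | 5-lithio derivative of 13 | [Li]c1cc(OC)c2c(c1)[C@@H](CO[Si](C(C)C)(C(C)C)C(C)C)[C@@H](c1ccc(O[Si](C(C)C)(C(C)C)C(C)C)c(OC)c1)O2 | intermediate (not isolated)
15 | (2S,3S)-7-methoxy-2-{3-methoxy-4-[(triisopropylsilyl)oxy]phenyl}-3-{[(triisopropylsilyl)oxy]methyl}-2,3-dihydro-1-benzofuran-5-carbaldehyde | O=Cc1cc(OC)c2c(c1)[C@@H](CO[Si](C(C)C)(C(C)C)C(C)C)[C@@H](c1ccc(O[Si](C(C)C)(C(C)C)C(C)C)c(OC)c1)O2 | intermediate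
16 | 5-iodovanillin (4-hydroxy-3-iodo-5-methoxybenzaldehyde) | COc1cc(C=O)cc(I)c1O | starting material
17 | 4-formyl-2-iodo-6-methoxyphenyl 2,2-dimethylpropanoate | COc1cc(C=O)cc(I)c1OC(=O)C(C)(C)C | intermediate
18 | 4-[bis(phenylsulfanyl)methyl]-2-iodo-6-methoxyphenyl 2,2-dimethylpropanoate | COc1cc(C(Sc2ccccc2)Sc2ccccc2)cc(I)c1OC(=O)C(C)(C)C | intermediate
19 | (5R)-5-{[(1R,2S,5R)-5-methyl-2-(propan-2-yl)cyclohexyl]oxy}furan-2(5H)-one | O=C1C=C[C@H](O[C@@H]2C[C@H](C)CC[C@H]2C(C)C)O1 | starting material
20 | lithiated dithioacetal from 18 | [Li]C(Sc1ccccc1)(Sc1ccccc1)c1cc(I)c(OC(=O)C(C)(C)C)c(OC)c1 | intermediate (not isolated)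
21 | lithium enolate of the (4R,5R) conjugate adduct | [Li]OC1=C[C@@H](C(Sc2ccccc2)(Sc2ccccc2)c2cc(I)c(OC(=O)C(C)(C)C)c(OC)c2)[C@H](O[C@@H]2C[C@H](C)CC[C@H]2C(C)C)O1 | intermediate (not isolated)
22 | (3S,4R,5R)-all-trans dithioacetal lactone, carbinol epimers | O=C1[C@H](C(O)c2cc(OC)c3c(c2)[C@@H](CO[Si](C(C)C)(C(C)C)C(C)C)[C@@H](c2ccc(O[Si](C(C)C)(C(C)C)C(C)C)c(OC)c2)O3)[C@@H](C(Sc2ccccc2)(Sc2ccccc2)c2cc(I)c(OC(=O)C(C)(C)C)c(OC)c2)[C@H](O[C@@H]2C[C@H](C)CC[C@H]2C(C)C)O1 | intermediate
23 | (3S,4R,5R)-all-trans keto lactone, carbinol epimers | O=C1[C@H](C(O)c2cc(OC)c3c(c2)[C@@H](CO[Si](C(C)C)(C(C)C)C(C)C)[C@@H](c2ccc(O[Si](C(C)C)(C(C)C)C(C)C)c(OC)c2)O3)[C@@H](C(=O)c2cc(I)c(OC(=O)C(C)(C)C)c(OC)c2)[C@H](O[C@@H]2C[C@H](C)CC[C@H]2C(C)C)O1 | intermediate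
24 | (2R,3R)-1-(4-hydroxy-3-iodo-5-methoxyphenyl)-2,3-bis(hydroxymethyl)-4-[(2S,3S)-dihydrobenzofuran-5-yl]butane-1,4-diol with TIPS ethers on ring D and on the C3 hydroxymethyl group, epimers at C1 and C4 | COc1cc(cc(I)c1O)C(O)[C@@H](CO)[C@H](CO)C(O)c1cc(OC)c2c(c1)[C@@H](CO[Si](C(C)C)(C(C)C)C(C)C)[C@@H](c1ccc(O[Si](C(C)C)(C(C)C)C(C)C)c(OC)c1)O2 | intermediate
25 | (7S,7'S,8R,8'R)-furofuran with free ring B iodophenol and bis-TIPS cis-phenylcoumaran | COc1cc(cc(I)c1O)[C@H]1OC[C@H]2[C@@H]1CO[C@@H]2c1cc(OC)c2c(c1)[C@@H](CO[Si](C(C)C)(C(C)C)C(C)C)[C@@H](c1ccc(O[Si](C(C)C)(C(C)C)C(C)C)c(OC)c1)O2 | intermediate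
26 | ring B tert-butyldimethylsilyl ether of 25 | COc1cc(cc(I)c1O[Si](C)(C)C(C)(C)C)[C@H]1OC[C@H]2[C@@H]1CO[C@@H]2c1cc(OC)c2c(c1)[C@@H](CO[Si](C(C)C)(C(C)C)C(C)C)[C@@H](c1ccc(O[Si](C(C)C)(C(C)C)C(C)C)c(OC)c1)O2 | intermediate
27 | 4-bromo-2-methoxyphenol | COc1cc(Br)ccc1O | starting material
28 | (4-bromo-2-methoxyphenoxy)(tert-butyl)dimethylsilane | COc1cc(Br)ccc1O[Si](C)(C)C(C)(C)C | intermediate
29 | 3-[(tert-butyldimethylsilyl)oxy]propanal | O=CCCO[Si](C)(C)C(C)(C)C | starting material
30 | {4-[(tert-butyldimethylsilyl)oxy]-3-methoxyphenyl}lithium | [Li]c1ccc(O[Si](C)(C)C(C)(C)C)c(OC)c1 | intermediate (not isolated)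
31 | rac-3-[(tert-butyldimethylsilyl)oxy]-1-{4-[(tert-butyldimethylsilyl)oxy]-3-methoxyphenyl}propan-1-ol | COc1cc(C(O)CCO[Si](C)(C)C(C)(C)C)ccc1O[Si](C)(C)C(C)(C)C | intermediate
32 | 3-[(tert-butyldimethylsilyl)oxy]-1-{4-[(tert-butyldimethylsilyl)oxy]-3-methoxyphenyl}propan-1-one | COc1cc(C(=O)CCO[Si](C)(C)C(C)(C)C)ccc1O[Si](C)(C)C(C)(C)C | intermediate
33 | (Z)-trimethylsilyl enol ether of 32 | COc1cc(/C(O[Si](C)(C)C)=C/CO[Si](C)(C)C(C)(C)C)ccc1O[Si](C)(C)C(C)(C)C | intermediate (not isolated)
34 | rac-2-bromo-3-[(tert-butyldimethylsilyl)oxy]-1-{4-[(tert-butyldimethylsilyl)oxy]-3-methoxyphenyl}propan-1-one | COc1cc(C(=O)C(Br)CO[Si](C)(C)C(C)(C)C)ccc1O[Si](C)(C)C(C)(C)C | intermediate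
35 | arylmagnesium chloride from 26 | COc1cc(cc([Mg]Cl)c1O[Si](C)(C)C(C)(C)C)[C@H]1OC[C@H]2[C@@H]1CO[C@@H]2c1cc(OC)c2c(c1)[C@@H](CO[Si](C(C)C)(C(C)C)C(C)C)[C@@H](c1ccc(O[Si](C(C)C)(C(C)C)C(C)C)c(OC)c1)O2 | intermediate (not isolated)
36 | arylzinc iodide from 35 | COc1cc(cc([Zn]I)c1O[Si](C)(C)C(C)(C)C)[C@H]1OC[C@H]2[C@@H]1CO[C@@H]2c1cc(OC)c2c(c1)[C@@H](CO[Si](C(C)C)(C(C)C)C(C)C)[C@@H](c1ccc(O[Si](C(C)C)(C(C)C)C(C)C)c(OC)c1)O2 | intermediate (not isolated)
37 | pentasilyl ether of the target, S at Cα | COc1cc(C(=O)[C@H](CO[Si](C)(C)C(C)(C)C)c2cc([C@H]3OC[C@H]4[C@@H]3CO[C@@H]4c3cc(OC)c4c(c3)[C@@H](CO[Si](C(C)C)(C(C)C)C(C)C)[C@@H](c3ccc(O[Si](C(C)C)(C(C)C)C(C)C)c(OC)c3)O4)cc(OC)c2O[Si](C)(C)C(C)(C)C)ccc1O[Si](C)(C)C(C)(C)C | intermediate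
38 | CNP0174045.1 | COc1cc(C(=O)[C@H](CO)c2cc([C@H]3OC[C@H]4[C@@H]3CO[C@@H]4c3cc(OC)c4c(c3)[C@@H](CO)[C@@H](c3ccc(O)c(OC)c3)O4)cc(OC)c2O)ccc1O | target

## Step count and risks

Total: 24 steps. Longest linear sequence: 18 steps (steps 1–11, 14–18, 23, 24).

**Step 17 (key step).** Ionization may stray to C2 of the cis-dihydrobenzofuran and epimerize it to trans. Equilibration may also stop short and leave an endo-aryl epimer, or a cation may be captured by a neighbouring arene, because cation lifetime rises as the oxygen nucleophiles are consumed. The fallback avoids cations altogether; it sets out from 24 and returns at 26.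
- Silylation of the phenol and the two primary hydroxyls (TBSCl, imidazole) gives the tris-TBS ether F1.
- Dess–Martin oxidation of both carbinols gives the 1,4-diketone F2.
- Corey–Bakshi–Shibata reduction with the methyl oxazaborolidine of the appropriate handedness and BH3·SMe2 sets both carbinols S by reagent control, giving diol F3.
- HF·pyridine removes the two primary TBS groups in preference to the aryl silyl ethers and the primary TIPS ether, giving tetraol F4.
- Tosyl chloride in pyridine converts the primary hydroxyls into the bis-tosylate F5.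
- NaH in THF closes both rings by 5-exo-tet Williamson displacement with retention at C7 and C7', which gives 26 directly.

**Step 23.** Transmetalation of the ortho-silyloxy arylzinc to nickel may be slow for steric reasons, the α-keto organonickel may lose the β-silyloxy group, and the ligand may discriminate poorly at Cα for this hindered pair. The fallback sets out from 26 and returns at 38.
- The TBS ether of 4'-hydroxy-3'-methoxyacetophenone F6 (from the commercial ketone and TBSCl) is α-arylated with 26 (Pd(OAc)2, XPhos, K3PO4, toluene, 80 °C) to give the deoxybenzoin F7.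
- TMSOTf and Et3N give its Z-trimethylsilyl enol ether F8.
- A Mukaiyama aldol with aqueous formaldehyde under Sc(OTf)3 and a chiral 2,2'-bipyridine diol gives the β-hydroxy ketone F9; the two Cα epimers are diastereomers and are separated by chromatography if selectivity is incomplete.
- Buffered fluoride as in step 24 then gives 38.

**Step 8.** Enantioselection may fall short with the ortho-methoxy substituent next to the ether oxygen, and the sense of induction is assigned only by analogy. The fallback replaces catalyst control by resolution; it sets out from 12 and returns to 12. Scalemic 12 is esterified with (S)-2-methoxy-2-phenylacetic acid (DCC, DMAP) to the diastereomeric ester F10, which is purified by crystallization or chromatography and cleaved with i-Bu2AlH back to 12.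

**Step 24.** Prolonged fluoride exposure, needed for the primary TIPS ether, may epimerize Cα or trigger loss of water or formaldehyde. The fallback changes from preserving the centre to separating and recycling; it sets out from crude 38 and returns at 38. The Cα epimer F11 is separated by preparative reversed-phase chromatography and re-equilibrated by brief exposure to a weak amine base in methanol, and the mixture is separated again.

**Step 14.** The aldol trapping may be incomplete because the valuable aldehyde is the limiting partner, and the lithium aldolate may revert on warming. The fallback runs the two bond formations separately; it sets out from 18 and 19 and returns at 22. The enolate 21 is quenched with acid to isolate the conjugate adduct F12; its enolate is regenerated with LiN(SiMe3)2, transmetalated with ZnCl2 and treated with 15 at −78 °C, the zinc aldolate being less prone to retro-aldol.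

## Further compounds

F1 | step 17 | tris-TBS ether of 24 (ring B phenol and both primary hydroxyls), carbinol epimers | COc1cc(cc(I)c1O[Si](C)(C)C(C)(C)C)C(O)[C@@H](CO[Si](C)(C)C(C)(C)C)[C@H](CO[Si](C)(C)C(C)(C)C)C(O)c1cc(OC)c2c(c1)[C@@H](CO[Si](C(C)C)(C(C)C)C(C)C)[C@@H](c1ccc(O[Si](C(C)C)(C(C)C)C(C)C)c(OC)c1)O2
F2 | step 17 | 1,4-diketone from F1 | COc1cc(cc(I)c1O[Si](C)(C)C(C)(C)C)C(=O)[C@@H](CO[Si](C)(C)C(C)(C)C)[C@H](CO[Si](C)(C)C(C)(C)C)C(=O)c1cc(OC)c2c(c1)[C@@H](CO[Si](C(C)C)(C(C)C)C(C)C)[C@@H](c1ccc(O[Si](C(C)C)(C(C)C)C(C)C)c(OC)c1)O2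
F3 | step 17 | (7S,7'S)-diol from F2 | COc1cc(cc(I)c1O[Si](C)(C)C(C)(C)C)[C@@H](O)[C@@H](CO[Si](C)(C)C(C)(C)C)[C@H](CO[Si](C)(C)C(C)(C)C)[C@H](O)c1cc(OC)c2c(c1)[C@@H](CO[Si](C(C)C)(C(C)C)C(C)C)[C@@H](c1ccc(O[Si](C(C)C)(C(C)C)C(C)C)c(OC)c1)O2
F4 | step 17 | (7S,7'S)-tetraol with ring B TBS ether | COc1cc(cc(I)c1O[Si](C)(C)C(C)(C)C)[C@@H](O)[C@@H](CO)[C@H](CO)[C@H](O)c1cc(OC)c2c(c1)[C@@H](CO[Si](C(C)C)(C(C)C)C(C)C)[C@@H](c1ccc(O[Si](C(C)C)(C(C)C)C(C)C)c(OC)c1)O2
F5 | step 17 | bis(4-methylbenzenesulfonate) of F4 at C9 and C9' | COc1cc(cc(I)c1O[Si](C)(C)C(C)(C)C)[C@@H](O)[C@@H](COS(=O)(=O)c3ccc(C)cc3)[C@H](COS(=O)(=O)c3ccc(C)cc3)[C@H](O)c1cc(OC)c2c(c1)[C@@H](CO[Si](C(C)C)(C(C)C)C(C)C)[C@@H](c1ccc(O[Si](C(C)C)(C(C)C)C(C)C)c(OC)c1)O2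
F6 | step 23 | 1-{4-[(tert-butyldimethylsilyl)oxy]-3-methoxyphenyl}ethan-1-one | COc1cc(C(C)=O)ccc1O[Si](C)(C)C(C)(C)C
F7 | step 23 | deoxybenzoin from 26 and F6 | COc1cc(C(=O)Cc2cc([C@H]3OC[C@H]4[C@@H]3CO[C@@H]4c3cc(OC)c4c(c3)[C@@H](CO[Si](C(C)C)(C(C)C)C(C)C)[C@@H](c3ccc(O[Si](C(C)C)(C(C)C)C(C)C)c(OC)c3)O4)cc(OC)c2O[Si](C)(C)C(C)(C)C)ccc1O[Si](C)(C)C(C)(C)C
F8 | step 23 | (Z)-trimethylsilyl enol ether of F7 | COc1cc(/C(O[Si](C)(C)C)=C/c2cc([C@H]3OC[C@H]4[C@@H]3CO[C@@H]4c3cc(OC)c4c(c3)[C@@H](CO[Si](C(C)C)(C(C)C)C(C)C)[C@@H](c3ccc(O[Si](C(C)C)(C(C)C)C(C)C)c(OC)c3)O4)cc(OC)c2O[Si](C)(C)C(C)(C)C)ccc1O[Si](C)(C)C(C)(C)C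
F9 | step 23 | (S)-β-hydroxy ketone, tetrasilyl ether of the target with free C3 hydroxyl of the propanone | COc1cc(C(=O)[C@H](CO)c2cc([C@H]3OC[C@H]4[C@@H]3CO[C@@H]4c3cc(OC)c4c(c3)[C@@H](CO[Si](C(C)C)(C(C)C)C(C)C)[C@@H](c3ccc(O[Si](C(C)C)(C(C)C)C(C)C)c(OC)c3)O4)cc(OC)c2O[Si](C)(C)C(C)(C)C)ccc1O[Si](C)(C)C(C)(C)C
F10 | step 8 | (S)-2-methoxy-2-phenylacetate of 12 | Brc1cc(OC)c2c(c1)[C@@H](COC(=O)[C@@H](OC)c1ccccc1)[C@@H](c1ccc(O[Si](C(C)C)(C(C)C)C(C)C)c(OC)c1)O2
F11 | step 24 | Cα epimer (R) of 38 | COc1cc(C(=O)[C@@H](CO)c2cc([C@H]3OC[C@H]4[C@@H]3CO[C@@H]4c3cc(OC)c4c(c3)[C@@H](CO)[C@@H](c3ccc(O)c(OC)c3)O4)cc(OC)c2O)ccc1O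
F12 | step 14 | (4R,5R)-conjugate adduct of 18 and 19 | O=C1C[C@@H](C(Sc2ccccc2)(Sc2ccccc2)c2cc(I)c(OC(=O)C(C)(C)C)c(OC)c2)[C@H](O[C@@H]2C[C@H](C)CC[C@H]2C(C)C)O1
A1 | alternative 1 | methyl (2S,3R)-5-bromo-7-methoxy-2-{3-methoxy-4-[(triisopropylsilyl)oxy]phenyl}-2,3-dihydro-1-benzofuran-3-carboxylate (identical with 11) | Brc1cc(OC)c2c(c1)[C@@H](C(=O)OC)[C@@H](c1ccc(O[Si](C(C)C)(C(C)C)C(C)C)c(OC)c1)O2
A2 | alternative 1 | (2R)-6-bromo-3-diazo-8-methoxy-2-{3-methoxy-4-[(triisopropylsilyl)oxy]phenyl}-2,3-dihydro-4H-chromen-4-one | O=C1C(=[N+]=[N-])[C@@H](c2ccc(O[Si](C(C)C)(C(C)C)C(C)C)c(OC)c2)Oc2c(OC)cc(Br)cc12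
A3 | alternative 2 | 2,6-diaryl-3,7-dioxabicyclo[3.3.0]octan-8-one with methoxymethyl-protected bromophenol ring B and dipivaloylated cis-phenylcoumaran | Brc1cc(cc(OC)c1OCOC)[C@H]3OC[C@H]4[C@@H]3C(=O)O[C@@H]4c3cc(OC)c4c(c3)[C@@H](COC(=O)C(C)(C)C)[C@@H](c3ccc(OC(=O)C(C)(C)C)c(OC)c3)O4
A4 | alternative 2 | ({[3-bromo-5-methoxy-4-(methoxymethoxy)phenyl](chloro)methoxy}methyl)trimethylsilane | COCOc1c(Br)cc(cc1OC)C(Cl)OC[Si](C)(C)C
A5 | alternative 2 | (5S)-5-[(2S,3S)-dipivaloylated phenylcoumaran-5-yl]furan-2(5H)-one | O=C1C=C[C@@H](c2cc(OC)c3c(c2)[C@@H](COC(=O)C(C)(C)C)[C@@H](c2ccc(OC(=O)C(C)(C)C)c(OC)c2)O3)O1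
A6 | alternative 3 | tris-TBS furofuran–phenylcoumaran with ring B bromide | Brc1cc(cc(OC)c1O[Si](C)(C)C(C)(C)C)[C@H]3OC[C@H]4[C@@H]3CO[C@@H]4c3cc(OC)c4c(c3)[C@@H](CO[Si](C)(C)C(C)(C)C)[C@@H](c3ccc(O[Si](C)(C)C(C)(C)C)c(OC)c3)O4
A7 | alternative 3 | (R)-aryl(oxiranyl)methyl (E)-cinnamyl ether of the TBS-protected phenylcoumaran, epoxide epimers | Brc1cc(cc(OC)c1O[Si](C)(C)C(C)(C)C)[C@@H](OC/C=C/c1cc(OC)c2c(c1)[C@@H](CO[Si](C)(C)C(C)(C)C)[C@@H](c1ccc(O[Si](C)(C)C(C)(C)C)c(OC)c1)O2)C1CO1
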